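**Strategy.** The route rests on disconnecting the ArCH2–CH2Ar' bond of the ethane-1,2-diyl bridge between the 3,5-dimethoxy-4-prenylphenyl ring (ring A) and the 2-methoxy-3,4-dioxygenated ring (ring B). Both bridge carbons are benzylic, so both are traced back to aldehyde carbons. A ruthenium(II)-catalysed, hydrazine-mediated reductive cross-coupling (carbonyl-umpolung olefination) joins the N–H hydrazone of the bis-MOM ring B aldehyde to the prenylated ring A aldehyde. It forges the bridge as a stilbene C=C, releasing only N2 and water. Diimide then saturates the bridge without touching the prenyl alkene, and MOM removal followed by 4-O-selective monoacetylation finishes the synthesis.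

Key step: step 4

Remark: the target has no stereocentre and no stereogenic double bond (the prenyl alkene carries two identical methyl groups), so no enantiocontrol is needed. MOM = methoxymethyl.

**Step 1**
Reactants: 1 4-bromo-3,5-dimethoxybenzaldehyde; 2 tributyl(3-methylbut-2-en-1-yl)stannane
Product: 3 3,5-dimethoxy-4-(3-methylbut-2-en-1-yl)benzaldehyde
Conditions: Pd(PPh3)4 (5 mol%), DMF, 100 °C
Reagents that add atoms: none
Why: Stille cross-coupling, in which the para-formyl group activates the hindered C–Br bond toward oxidative addition and reductive elimination from the less substituted terminus of the prenyl–palladium intermediate should give the linear prenyl arene.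

**Step 2**
Reactants: 4 2,3,4-trihydroxybenzaldehyde
Product: 5 2-hydroxy-3,4-bis(methoxymethoxy)benzaldehyde
Conditions: MOMCl (2.1 equiv), K2CO3, acetone, 0 °C → rt
Reagents that add atoms: chloromethyl methyl ether (MOMCl), COCCl
Why: Regioselective Williamson-type O-alkylation, because the 2-OH is locked in a hydrogen bond to the formyl oxygen and is the least nucleophilic, so two equivalents of MOMCl should cap only the 3- and 4-hydroxyls.

**Step 3**
Reactants: 5 2-hydroxy-3,4-bis(methoxymethoxy)benzaldehyde
Product: 6 2-methoxy-3,4-bis(methoxymethoxy)benzaldehyde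
Conditions: MeI, K2CO3, DMF, 40 °C
Reagents that add atoms: iodomethane, CI
Why: Williamson ether synthesis, in which the remaining chelated phenol is methylated under slightly more forcing conditions that leave the MOM acetals and the aldehyde untouched.

**Step 4**
Reactants: 6 2-methoxy-3,4-bis(methoxymethoxy)benzaldehyde; 7 hydrazine monohydrate; 3 3,5-dimethoxy-4-(3-methylbut-2-en-1-yl)benzaldehyde
Product: 9 (E)-1-[3,5-dimethoxy-4-(3-methylbut-2-en-1-yl)phenyl]-2-[2-methoxy-3,4-bis(methoxymethoxy)phenyl]ethene, via benzaldehyde hydrazone 8 (not isolated)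
Conditions: 6, N2H4·H2O (1.1 equiv), THF, rt; then 3, [Ru(p-cymene)Cl2]2 (cat.), dmpe (cat.), KOtBu (sub-stoich.), THF, 45 °C, Ar
Reagents that add atoms: none
Why: Ru(II)/dmpe binds the deprotonated N–H hydrazone 8, whose carbon acts as a benzylic carbanion equivalent and adds to the formyl carbon of 3 through a chair-like six-membered transition state; base-induced loss of N2 from the resulting β-alkoxy diazene gives a benzylic carbanion that expels hydroxide (E1cB), leaving a C=C bond between the two former aldehyde carbons. The closest known reaction type is the ruthenium-catalysed, hydrazine-mediated reductive cross-coupling of two aryl carbonyl compounds to olefins, a catalytic cross-McMurry equivalent. No ring is closed and no stereocentre is formed; the alkene geometry (E expected) is irrelevant because step 5 saturates it. The step needs cross- over homo-coupling and olefin over carbinol formation: the hydrazone is preformed from the more electron-rich, less electrophilic aldehyde 6 (ortho and para oxygen donors), whereas 3, whose methoxy groups are meta to the formyl group, is the better acceptor, and the doubly benzylic adduct favours elimination. The prenyl alkene, the MOM acetals and the aryl ethers are inert to the catalyst and base.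

**Step 5**
Reactants: 9 (E)-1-[3,5-dimethoxy-4-(3-methylbut-2-en-1-yl)phenyl]-2-[2-methoxy-3,4-bis(methoxymethoxy)phenyl]ethene
Product: 10 1-{2-[3,5-dimethoxy-4-(3-methylbut-2-en-1-yl)phenyl]ethyl}-2-methoxy-3,4-bis(methoxymethoxy)benzene
Conditions: TsNHNH2 (added in portions), NaOAc, DME/H2O, reflux
Reagents that add atoms: none
Why: Diimide reduction (concerted syn transfer of H2), which should reduce the 1,2-disubstituted styrenic C=C much faster than the trisubstituted prenyl alkene while the metal-free conditions leave MOM and aryl ethers intact; no stereocentre is created.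

**Step 6**
Reactants: 10 1-{2-[3,5-dimethoxy-4-(3-methylbut-2-en-1-yl)phenyl]ethyl}-2-methoxy-3,4-bis(methoxymethoxy)benzene
Product: 11 4-{2-[3,5-dimethoxy-4-(3-methylbut-2-en-1-yl)phenyl]ethyl}-3-methoxybenzene-1,2-diol
Conditions: HCl (3 M aq.), MeOH, 40 °C, Ar
Reagents that add atoms: none
Why: Acid-catalysed acetal exchange (MOM ether cleavage by methanol) frees both phenols, and the prenyl group, flanked by two methoxy groups and lacking an ortho hydroxyl to cyclise onto, should survive dilute methanolic HCl.

**Step 7**
Reactants: 11 4-{2-[3,5-dimethoxy-4-(3-methylbut-2-en-1-yl)phenyl]ethyl}-3-methoxybenzene-1,2-diol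
Product: 12 4-{2-[3,5-dimethoxy-4-(3-methylbut-2-en-1-yl)phenyl]ethyl}-2-hydroxy-3-methoxyphenyl acetate (target)
Conditions: Ac2O (1.0 equiv), Et3N, CH2Cl2, −20 → 0 °C, Ar
Reagents that add atoms: acetic anhydride, CC(=O)OC(C)=O
Why: Selective O-acylation of the less hindered 4-OH (one ortho substituent) over the 3-OH, which is flanked by OMe and OH and hydrogen-bonded to the methoxy oxygen; base-mediated ortho-acyl migration is expected to favour the same, less congested 4-O-acetate.

**Compound list**

1 | 4-bromo-3,5-dimethoxybenzaldehyde | COc1cc(C=O)cc(OC)c1Br | starting material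
2 | tributyl(3-methylbut-2-en-1-yl)stannane | CCCC[Sn](CCCC)(CCCC)CC=C(C)C | starting material
3 | 3,5-dimethoxy-4-(3-methylbut-2-en-1-yl)benzaldehyde | COc1cc(C=O)cc(OC)c1CC=C(C)C | intermediate
4 | 2,3,4-trihydroxybenzaldehyde | O=Cc1ccc(O)c(O)c1O | starting material
5 | 2-hydroxy-3,4-bis(methoxymethoxy)benzaldehyde | COCOc1ccc(C=O)c(O)c1OCOC | intermediate
6 | 2-methoxy-3,4-bis(methoxymethoxy)benzaldehyde | COCOc1ccc(C=O)c(OC)c1OCOC | intermediate
7 | hydrazine monohydrate | NN.O | starting material
8 | (E)-[2-methoxy-3,4-bis(methoxymethoxy)benzylidene]hydrazine (formed in the flask, not isolated) | COCOc1ccc(/C=N/N)c(OC)c1OCOC | intermediate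
9 | (E)-1-[3,5-dimethoxy-4-(3-methylbut-2-en-1-yl)phenyl]-2-[2-methoxy-3,4-bis(methoxymethoxy)phenyl]ethene | COCOc1ccc(/C=C/c2cc(OC)c(CC=C(C)C)c(OC)c2)c(OC)c1OCOC | intermediate
10 | 1-{2-[3,5-dimethoxy-4-(3-methylbut-2-en-1-yl)phenyl]ethyl}-2-methoxy-3,4-bis(methoxymethoxy)benzene | COCOc1ccc(CCc2cc(OC)c(CC=C(C)C)c(OC)c2)c(OC)c1OCOC | intermediate
11 | 4-{2-[3,5-dimethoxy-4-(3-methylbut-2-en-1-yl)phenyl]ethyl}-3-methoxybenzene-1,2-diol | COc1cc(CCc2ccc(O)c(O)c2OC)cc(OC)c1CC=C(C)C | intermediate
12 | 4-{2-[3,5-dimethoxy-4-(3-methylbut-2-en-1-yl)phenyl]ethyl}-2-hydroxy-3-methoxyphenyl acetate | COc1cc(CCc2ccc(OC(C)=O)c(O)c2OC)cc(OC)c1CC=C(C)C | target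

**Step count.** Total: 7 steps. Longest linear sequence: 6 steps (4 → 5 → 6 → 9 → 10 → 11 → 12; step 1 is the convergent branch).

**Steps most likely to fail**

1. Step 4 (key step). The risk is hydrazone exchange and azine formation leading to homo-coupled olefins, or arrest at the carbinol stage by protonation instead of elimination. The fallback is a Wittig olefination that forms the same bridge bond; it sets out from aldehyde 3 and returns at stilbene 9. Reduction of 3 (NaBH4, MeOH, 0 °C) should give [3,5-dimethoxy-4-(3-methylbut-2-en-1-yl)phenyl]methanol F1. Appel bromination (CBr4, PPh3, CH2Cl2, 0 °C) should give 5-(bromomethyl)-1,3-dimethoxy-2-(3-methylbut-2-en-1-yl)benzene F2. Heating with PPh3 in toluene at 80 °C should give [3,5-dimethoxy-4-(3-methylbut-2-en-1-yl)benzyl]triphenylphosphonium bromide F3. Deprotonation with KOtBu in THF at 0 °C should give the semi-stabilised ylide [3,5-dimethoxy-4-(3-methylbut-2-en-1-yl)benzylidene]triphenylphosphorane F4, which is condensed in the same flask with aldehyde 6 to give stilbene 9. Any Z isomer converges in step 5.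

2. Step 5. The risk is insufficient rate discrimination by diimide, so that the prenyl alkene is partly saturated along with the bridge. The fallback moves the prenylation behind the reduction; it sets out from bromo aldehyde 1 and hydrazone 8 and returns at bibenzyl 10. The ruthenium-catalysed coupling of step 4, run with 1 in place of 3, should give (E)-1-(4-bromo-3,5-dimethoxyphenyl)-2-[2-methoxy-3,4-bis(methoxymethoxy)phenyl]ethene F5. Diimide reduction (TsNHNH2, NaOAc, DME/H2O, reflux), now with no competing alkene, should give 1-[2-(4-bromo-3,5-dimethoxyphenyl)ethyl]-2-methoxy-3,4-bis(methoxymethoxy)benzene F6. Stille coupling of F6 with stannane 2 (Pd2(dba)3, P(t-Bu)3, dioxane, 100 °C) should then give 10.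

3. Step 7. The risk is statistical over-acetylation to the diacetate and partial acylation of, or acyl migration to, the 3-oxygen. The fallback replaces acyl transfer by orthoester opening; it sets out from catechol 11 and returns at target 12. Heating 11 with trimethyl orthoacetate and catalytic PPTS in toluene at 80 °C should give the cyclic orthoacetate 2-methoxy-2-methyl-1,3-benzodioxole derivative F7 (racemic at the orthoester carbon, a centre that is destroyed on opening). Mild hydrolysis (AcOH/H2O/THF, 0 °C) can then give only monoacetate. Collapse of the hemi-orthoester is expected to expel the more acidic, doubly ortho-oxygenated 3-phenol, leaving the acetate on the 4-oxygen as in 12.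

**Further compounds**

F1 | step 4 | [3,5-dimethoxy-4-(3-methylbut-2-en-1-yl)phenyl]methanol | COc1cc(CO)cc(OC)c1CC=C(C)C
F2 | step 4 | 5-(bromomethyl)-1,3-dimethoxy-2-(3-methylbut-2-en-1-yl)benzene | COc1cc(CBr)cc(OC)c1CC=C(C)C
F3 | step 4 | [3,5-dimethoxy-4-(3-methylbut-2-en-1-yl)benzyl]triphenylphosphonium bromide | COc1cc(C[P+](c2ccccc2)(c2ccccc2)c2ccccc2)cc(OC)c1CC=C(C)C.[Br-]
F4 | step 4 | [3,5-dimethoxy-4-(3-methylbut-2-en-1-yl)benzylidene]triphenylphosphorane | COc1cc(C=P(c2ccccc2)(c2ccccc2)c2ccccc2)cc(OC)c1CC=C(C)C
F5 | step 5 | (E)-1-(4-bromo-3,5-dimethoxyphenyl)-2-[2-methoxy-3,4-bis(methoxymethoxy)phenyl]ethene | COCOc1ccc(/C=C/c2cc(OC)c(Br)c(OC)c2)c(OC)c1OCOC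
F6 | step 5 | 1-[2-(4-bromo-3,5-dimethoxyphenyl)ethyl]-2-methoxy-3,4-bis(methoxymethoxy)benzene | COCOc1ccc(CCc2cc(OC)c(Br)c(OC)c2)c(OC)c1OCOC
F7 | step 7 | 5-{2-[3,5-dimethoxy-4-(3-methylbut-2-en-1-yl)phenyl]ethyl}-2,4-dimethoxy-2-methyl-1,3-benzodioxole (racemic) | COc1cc(CCc2ccc3OC(C)(OC)Oc3c2OC)cc(OC)c1CC=C(C)C
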